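The readings come from a simulation with made-up constants; the scatter is artificial.

Molar per minute is the unit I reckon in: I follow the rate of target formation from electrophile and nucleophile, and what slows it.

| setting | Sunday's | Saturday's | flask |
|---|---|---|---|
| electrophile | 0.020 M | 0.020 M | 0.020 M |
| nucleophile | 0.016 M | 0.032 M | 0.0160 M |
| remark | the very flask that is asked about, followed so far | run made earlier |  |
| time |  |  | 2.0 h |

| run | time / min | target / % |
|---|---|---|
| Sunday's | 4.00 | 8.5 |
| Sunday's | 12.0 | 18.8 |
| Sunday's | 20.0 | 22.6 |
| Sunday's | 30.0 | 26.7 |
| Sunday's | 40.0 | 28.2 |
| Sunday's | 60.0 | 29.7 |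
| Sunday's | 80.0 | 29.8 |
| Saturday's | 4.00 | 15.2 |
| Saturday's | 8.00 | 24.8 |
| Saturday's | 10.0 | 26.5 |
| Saturday's | 15.0 | 34.2 |
| Saturday's | 20.0 | 35.2 |
| Saturday's | 25.0 | 37.7 |

(scatter of a reading: 1 percentage point)

- red: change nothing and wait 4.0 h more
- blue: at 2.0 h take out 90% of the target then present, then wait 4.0 h
- amber: at 2.0 h add nucleophile, 100% of the amount charged, then wait 4.0 h
- ochre: at 2.0 h add electrophile, 50.0% of the amount charged, then wait 4.0 h

1. target, in percent of the electrophile first charged, at 2.0 h
2. the option that brings most further target ("none" if no option brings more than 2 percentage points) (red / blue / amber / ochre / none)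
3. target present, with what was taken out counted in, in percent of the electrophile first charged, after red
4. target present, with what was taken out counted in, in percent of the electrophile first charged, after blue

- removed target is counted in
- additions bring no volume worth counting

The first readings give the starting rate v₀ of each run:

Sunday: v₀ = 4.25 × 10⁻⁴ M min⁻¹
Saturday: v₀ = 7.60 × 10⁻⁴ M min⁻¹

Saturday's nucleophile charge is twice Sunday's and its rate is 1.79 times higher, so I take the rate as proportional to nucleophile. I also take it as proportional to electrophile. Sunday's late rate, between 30.0 min and 80.0 min, reads

v = 1.24 × 10⁻⁵ M min⁻¹, slower by a factor of 34.3.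

If each target costs one electrophile, electrophile has kept 70.2% of its level. The remaining slowing I lay on nucleophile, the limiting reagent, which must then stand at a fraction 0.0416, less than electrophile.

Dividing the rate of nucleophile loss by the rate of target gain removes time. This gives ν, the nucleophile spent per target made:

ν = 2.57

The nucleophile still free then buys about 1.3 percentage points. Red, blue and ochre add none, so I commit to 29.8% now and about 31.1% after red or blue. Saturday's run has amber's total nucleophile and stands 7.9 points above Sunday's, so amber is my choice.

The forecast gives 30% now, 30% after red, 42% after blue, and amber: “Amber wins either way”. The flask gives 30.3% now, 30.9% after red, 31.3% after blue, and amber, which gains 10 points.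

    electrophile + nucleophile → acid set free + target (k = 1.70 L mol⁻¹ min⁻¹)
    nucleophile + acid set free ⇌ protonated nucleophile, settled at all times (K = 4.90 × 10⁵ L mol⁻¹)
    nucleophile + target → over-reaction product (k = 1.40 L mol⁻¹ min⁻¹)

Red, blue and ochre gain 0.58 points, 0.98 points and 1.1 points, each under my allowance, with 0.499% of the nucleophile free at 120 min. Amber's gain in this flask owes a part to the pairing of nucleophile with acid set free: without that pairing, amber changes target by −13 points instead of 10 points. For the same flask with 0.0064 M of nucleophile, ν gives 12.4% of target, and that neighbour holds 14.7%.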